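Ring A is treated as the aromatic tautomer of a cyclohexane-1,3,5-trione: C3–C4–C5, with the C3 methyl and the C5 bridge methylene, is the α-CH2–CO–α′-CH2 triad of a ketone, and C2–C1–C6 is a malonyl unit. Cutting C5–C6 and C2–C3 leaves a 1-arylpentan-3-one bearing the complete, benzyl-protected ring B. Malonyl dichloride acylates both α-carbons of its triethylsilyl enol ether in one operation, closing ring A and aromatising it, so the unsymmetrical bridge is never in question. Hydrogenolysis and double butyrylation at C1 and C5′ then finish the target.

Key step: step 6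

Remark: the target has no stereocentre; the only stereochemical labels in the route are the alkene geometries of two intermediates, both erased in the key step. 2-Methylphloroglucinol and diethyl (2-oxobutyl)phosphonate are taken as purchasable.

Step 1
Reactants: 1 2-methylphloroglucinol
Product: 3 2,4,6-trihydroxy-3-methylbenzaldehyde, via aryl dimethyliminium chloride 2 (not isolated)
Conditions: POCl3, DMF, EtOAc, 0 °C to rt; then H2O, 60 °C
Reagents that add atoms: N,N-dimethylformamide, CN(C)C=O; water, O
Why: Vilsmeier–Haack formylation; the two unsubstituted ring carbons of 1 are equivalent, the iminium group of 2 deactivates the ring against a second attack, and hydrolysis releases the aldehyde.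

Step 2
Reactants: 3 2,4,6-trihydroxy-3-methylbenzaldehyde
Product: 4 2,6-dihydroxy-4-methoxy-3-methylbenzaldehyde
Conditions: Me2SO4 (1.0 equiv), K2CO3 (1.0 equiv), acetone, 0 °C to rt
Reagents that add atoms: dimethyl sulfate, COS(=O)(=O)OC
Why: Williamson O-methylation; the hydroxyl para to the formyl group is the most acidic and the only one not held in a hydrogen bond to the carbonyl, so one equivalent of base and of a hard methylating agent should alkylate it first.

Step 3
Reactants: 4 2,6-dihydroxy-4-methoxy-3-methylbenzaldehyde
Product: 5 2,6-bis(benzyloxy)-4-methoxy-3-methylbenzaldehyde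
Conditions: BnBr (2.5 equiv), K2CO3 (3 equiv), DMF, 60 °C
Reagents that add atoms: benzyl bromide, BrCc1ccccc1
Why: Williamson benzylation; excess base in a dipolar aprotic solvent with mild heating should break the hydrogen bonds of both ortho hydroxyls and alkylate them on oxygen, and the aldehyde cannot enolise.

Step 4
Reactants: 5 2,6-bis(benzyloxy)-4-methoxy-3-methylbenzaldehyde; 6 diethyl (2-oxobutyl)phosphonate
Product: 7 (E)-1-[2,6-bis(benzyloxy)-4-methoxy-3-methylphenyl]pent-1-en-3-one
Conditions: 6, NaH, THF, 0 °C; then 5, reflux
Reagents that add atoms: diethyl (2-oxobutyl)phosphonate (compound 6), CCC(=O)CP(=O)(OCC)OCC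
Why: Horner–Wadsworth–Emmons olefination; the stabilised β-ketophosphonate anion adds to the non-enolisable aldehyde and eliminates phosphate to give the (E)-enone, with the ethyl ketone in place without any aldol regiochemistry problem.

Step 5
Reactants: 7 (E)-1-[2,6-bis(benzyloxy)-4-methoxy-3-methylphenyl]pent-1-en-3-one
Product: 8 (Z)-({1-[2,6-bis(benzyloxy)-4-methoxy-3-methylphenyl]pent-2-en-3-yl}oxy)triethylsilane
Conditions: Et3SiH (1.5 equiv), RhCl(PPh3)3 (1 mol %), toluene, 55 °C; evaporate, filter through Florisil (hexane) under argon, use at once
Reagents that add atoms: triethylsilane, CC[SiH](CC)CC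
Why: Rhodium-catalysed 1,4-hydrosilylation of an enone (Ojima type); a monohydrosilane delivers silicon to oxygen and hydrogen to the β-carbon through the s-cis conformer, which should give the (Z)-silyl enol ether regiospecifically and leave the benzyl ethers untouched.

Step 6
Reactants: 8 (Z)-({1-[2,6-bis(benzyloxy)-4-methoxy-3-methylphenyl]pent-2-en-3-yl}oxy)triethylsilane; 9 malonyl dichloride
Product: 12 2-{[2,6-bis(benzyloxy)-4-methoxy-3-methylphenyl]methyl}-4-methylbenzene-1,3,5-triol, via 3,5-dioxoheptanoyl chloride 10 (not isolated), via cyclohexane-1,3,5-trione 11 (not isolated)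
Conditions: slow addition of 8 to 9 (1.1 equiv), Et2O, −78 °C to −20 °C; aq. NaHCO3 work-up
Reagents that add atoms: malonyl dichloride (compound 9), O=C(Cl)CC(=O)Cl
Why: The nucleophilic carbon C5 of enol ether 8 attacks one acyl chloride of 9 and the silyloxocarbenium ion collapses with loss of Et3SiCl (C5–C6 formed, giving 10); the C4 carbonyl of 10 then enolises toward C3, which attacks the remaining acyl chloride with loss of HCl (C2–C3 formed, giving 11), and 11 enolises to the arene 12. The closest known reaction type is the Effenberger condensation of ketone silyl enol ethers with malonyl dichloride, which delivers 2,4-disubstituted phloroglucinols from ketones with two α-methylene groups. Ring A closes by a 6-(enolendo)-exo-trig attack. No stereocentre survives, since the sp3 centres of 10 and 11 are erased on aromatisation, and because both flanks of the C4 carbonyl are acylated, either regio- or geometric isomer of the enol ether would converge on 12. Chemoselectivity for the enol ether over the free C5′ position of ring B rests on the much higher π-nucleophilicity of a silyl enol ether toward an acid chloride at −78 °C in the absence of a Lewis acid, on the benzyl ethers that keep the ring B oxygens out of play, and on the lack of any free ring B position within reach of the tethered acyl chloride of 10. Closure through carbon and not through oxygen is favoured because C3 and C5 each keep a hydrogen, so the carbocycle is drained irreversibly into the aromatic triol, and slow addition of 8 to a slight excess of 9 prevents one malonyl unit from capturing two enol ethers.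

Step 7
Reactants: 12 2-{[2,6-bis(benzyloxy)-4-methoxy-3-methylphenyl]methyl}-4-methylbenzene-1,3,5-triol
Product: 13 2-[(2,6-dihydroxy-4-methoxy-3-methylphenyl)methyl]-4-methylbenzene-1,3,5-triol
Conditions: H2 (1 atm), 10% Pd/C, EtOAc/MeOH, rt; handled under argon
Reagents that add atoms: none
Why: Catalytic hydrogenolysis cleaves only the two benzyl–oxygen bonds; the diarylmethane C–C bond and the aryl methyl ether are inert, and debenzylation is placed before acylation so that no ketone is present to be over-reduced.

Step 8
Reactants: 13 2-[(2,6-dihydroxy-4-methoxy-3-methylphenyl)methyl]-4-methylbenzene-1,3,5-triol; 14 butyric acid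
Product: 15 1-{3-[(3-butanoyl-2,6-dihydroxy-4-methoxy-5-methylphenyl)methyl]-2,4,6-trihydroxy-5-methylphenyl}butan-1-one
Conditions: 14 (3 equiv), BF3·OEt2 (solvent), 70 °C; then aq. NaOAc
Reagents that add atoms: butyric acid (compound 14), CCCC(=O)O
Why: Friedel–Crafts C-acylation of polyphenols by a carboxylic acid in BF3·OEt2 (any phenyl ester formed first rearranges in the Fries sense); each ring offers exactly one unsubstituted carbon, C1 between two hydroxyls and C5′ between methoxy and hydroxyl, each new ketone deactivates its own ring as a hydrogen-bonded ortho-hydroxyaryl ketone, and BF3 should not cleave the aryl methyl ether.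

Compound list
1 | 2-methylphloroglucinol (2-methylbenzene-1,3,5-triol) | Cc1c(O)cc(O)cc1O | starting material
2 | [(2,4,6-trihydroxy-3-methylphenyl)methylidene]dimethylammonium chloride (not isolated) | C[N+](C)=Cc1c(O)cc(O)c(C)c1O.[Cl-] | intermediate
3 | 2,4,6-trihydroxy-3-methylbenzaldehyde | Cc1c(O)cc(O)c(C=O)c1O | intermediate
4 | 2,6-dihydroxy-4-methoxy-3-methylbenzaldehyde | COc1cc(O)c(C=O)c(O)c1C | intermediate
5 | 2,6-bis(benzyloxy)-4-methoxy-3-methylbenzaldehyde | COc1cc(OCc2ccccc2)c(C=O)c(OCc2ccccc2)c1C | intermediate
6 | diethyl (2-oxobutyl)phosphonate | CCC(=O)CP(=O)(OCC)OCC | starting material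
7 | (E)-1-[2,6-bis(benzyloxy)-4-methoxy-3-methylphenyl]pent-1-en-3-one | CCC(=O)/C=C/c1c(OCc2ccccc2)cc(OC)c(C)c1OCc1ccccc1 | intermediate
8 | (Z)-({1-[2,6-bis(benzyloxy)-4-methoxy-3-methylphenyl]pent-2-en-3-yl}oxy)triethylsilane | CC/C(O[Si](CC)(CC)CC)=C/Cc1c(OCc2ccccc2)c(C)c(OC)cc1OCc1ccccc1 | intermediate
9 | malonyl dichloride | O=C(Cl)CC(=O)Cl | starting material
10 | 4-{[2,6-bis(benzyloxy)-4-methoxy-3-methylphenyl]methyl}-3,5-dioxoheptanoyl chloride (racemic, not isolated) | CCC(=O)C(Cc1c(OCc2ccccc2)c(C)c(OC)cc1OCc1ccccc1)C(=O)CC(=O)Cl | intermediate
11 | 2-{[2,6-bis(benzyloxy)-4-methoxy-3-methylphenyl]methyl}-4-methylcyclohexane-1,3,5-trione (stereoisomer mixture, not isolated) | CC1C(=O)CC(=O)C(Cc2c(OCc3ccccc3)c(C)c(OC)cc2OCc2ccccc2)C1=O | intermediate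
12 | 2-{[2,6-bis(benzyloxy)-4-methoxy-3-methylphenyl]methyl}-4-methylbenzene-1,3,5-triol | Cc1c(O)cc(O)c(Cc2c(OCc3ccccc3)c(C)c(OC)cc2OCc2ccccc2)c1O | intermediate
13 | 2-[(2,6-dihydroxy-4-methoxy-3-methylphenyl)methyl]-4-methylbenzene-1,3,5-triol | Cc1c(O)cc(O)c(Cc2c(O)c(C)c(OC)cc2O)c1O | intermediate
14 | butyric acid | CCCC(=O)O | starting material
15 | 1-{3-[(3-butanoyl-2,6-dihydroxy-4-methoxy-5-methylphenyl)methyl]-2,4,6-trihydroxy-5-methylphenyl}butan-1-one | CCCC(=O)c1c(O)c(C)c(O)c(Cc2c(O)c(C)c(OC)c(C(=O)CCC)c2O)c1O | target

Total step count: 8. Longest linear sequence: 8 steps (1 to 15).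

Steps most likely to fail

Step 6. Ring closure may run through the enol oxygen (lactonisation to a pyranone) instead of through C3. The acid chloride may also acylate ring B or the freshly formed phenols, and the HCl released may protodesilylate unreacted enol ether. The fallback sets out from aldehyde 5 and starting material 1 and comes back at 12; it gives up ring construction and joins two finished rings at the C5–CH2 bond. NaBH4 (THF/MeOH, 0 °C) should reduce 5 to [2,6-bis(benzyloxy)-4-methoxy-3-methylphenyl]methanol F1. F1 is then added slowly to an excess of 2-methylphloroglucinol 1 (4 equiv) with catalytic TsOH·H2O in MeCN at 0 °C. The trialkoxy-stabilised benzylic cation should alkylate one of the two equivalent free carbons of 1 (Friedel–Crafts benzylation) and give 12. The excess of 1 suppresses double benzylation and self-condensation of F1 and is removed by aqueous washing.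

Step 8. At the temperature needed for the second acylation the electron-rich diarylmethane may suffer acid-promoted scission of the methylene bridge or cyclodehydration between the hydroxyls that flank it, and the second ring may acylate incompletely. The fallback sets out from 13 and comes back at 15; it moves the C–C bond formation from hot Lewis acid to nitrilium chemistry at 0 °C (Houben–Hoesch reaction). Butyronitrile (excess), ZnCl2 and dry HCl in Et2O at 0 °C should add at C1 and C5′ and precipitate 2-butanimidoyl-4-[(3-butanimidoyl-2,6-dihydroxy-4-methoxy-5-methylphenyl)methyl]-6-methylbenzene-1,3,5-triol F2 as its bis-hydrochloride. Hydrolysis of this salt in water at 80 °C should give 15.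

Step 2. Methylation may continue to a second hydroxyl, take place at a chelated ortho oxygen, or occur at the ring carbon C5′ in competition with the wanted mono-O-methylation. The fallback sets out from 3 and comes back at 4; it sets the site selectivity in a deprotection instead of a protection. Exhaustive methylation (Me2SO4 in excess, K2CO3, acetone, reflux) should give 2,4,6-trimethoxy-3-methylbenzaldehyde F3. BCl3 (excess, CH2Cl2, −78 °C to rt, prolonged) should then cleave only the two methoxy groups ortho to the formyl group, because only they can form a six-membered boron chelate with the carbonyl oxygen. The para methyl ether remains.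

Further compounds
F1 | step 6 | [2,6-bis(benzyloxy)-4-methoxy-3-methylphenyl]methanol | COc1cc(OCc2ccccc2)c(CO)c(OCc2ccccc2)c1C
F2 | step 8 | 2-butanimidoyl-4-[(3-butanimidoyl-2,6-dihydroxy-4-methoxy-5-methylphenyl)methyl]-6-methylbenzene-1,3,5-triol | CCCC(=N)c1c(O)c(C)c(O)c(Cc2c(O)c(C)c(OC)c(C(=N)CCC)c2O)c1O
F3 | step 2 | 2,4,6-trimethoxy-3-methylbenzaldehyde | COc1cc(OC)c(C=O)c(OC)c1C
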